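## Structural features

The target is a linear tridepside: three benzene rings joined head to tail by two aryl ester bonds, from the carbonyl on C1 of ring A to O4' of ring B and from the carbonyl on C1' of ring B to O4'' of ring C. Ring A is a 2,4,5-trihydroxy-6-methylbenzoyl unit (a hydroxyhydroquinone), ring B a 2'-methoxy-6'-methylbenzoyl unit, and ring C a 2''-hydroxy-6''-methylbenzoic acid. There is no stereocentre, so the problem is regiochemical: seven oxygen functions must be told apart (three free phenols on ring A, one methyl ether, two acylated phenols, and one free phenol beside the free acid). Each acyl carbon sits between two ortho substituents, so every acyl transfer is hindered. The two aryl esters are the fragile links, since hydroxide, alkoxide or free phenoxide cleaves or scrambles them, which rules out a hydrolytic unmasking at the end. Deprotected ring A is oxidised by air to a hydroxyquinone in any basic medium, and the salicylic acid of ring C decarboxylates on heating. The real difficulty is to make O4'' the only acylated oxygen of ring C and to release O2'', the C1'' acid and the three ring A phenols without a basic step. The key step exploits the fact that ring C (carboxyl on C1'' between the oxygen-bearing C2'' and the methyl-bearing C6'', second oxygen on C4'') is the dehydrogenated form of a 6-methyl-2,4-dioxocyclohexane-1-carboxylate, which two four-carbon esters assemble and in which O4'' is the exposed oxygen of a vinylogous acid.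

## Logic of the disconnections

**23 back to 22.** The three O–CH2Ph bonds on ring A and the O–CH2Ph bond of the C1'' carboxyl are cut. The last operation must be neutral because both depside esters and the air-sensitive ring A have to survive it, and hydrogenolysis meets that need. One kind of protecting group then covers everything that needs masking, and O2'' needs none. The forward step demands that 22 carry no other reducible group and no catalyst poison, so selenium residues from the preceding step must be removed completely.

**22 back to 18.** Hydrogen is formally added back across C1''–C6'', so the O2'' phenol becomes the C2'' ketone of a β-keto ester. In the dihydro ring the two oxygens of ring C are chemically different (a ketone and an enol ester), so O2'' never needs protection. The forward step must dehydrogenate exactly C1''–C6'' without base or nucleophile. C1'' is the only doubly activated carbon and C6''–H the only β-hydrogen, which suits a selenoxide syn-elimination.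

**18 back to 10 and 16.** The ester bond between the ring B carbonyl and O4'' is cut. This is the most convergent cut: it separates the ring A–ring B acid from a six-carbon ring that carries no aromatic ring yet. The forward step must deliver the acyl group to O4'' and not to O2'' or C3'', and must activate the hindered acid 10 (as 17) without touching its own aryl ester.

**16 back to 14 and 13 (key disconnection), and 13 back to 11 and 12.** C1''–C6'' and C3''–C4'' are cut. All six ring carbons, the methyl group and the carboxyl then come from two simple esters, and the methyl group is placed next to the carboxyl-bearing carbon by construction. The forward step needs an alkoxide matched to both esters and a full equivalent of base. 13 is reduced to 11 and 12 by cutting its ester C–O bond.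

**10 back to 9 and 8.** The C1' carboxyl is traced to a formyl group, and the O2'–CH3 bond is cut. The formyl group is a latent carboxyl that is inert to acylation and alkylation and needs no deprotection. It also holds O2' in a hydrogen bond, which is what distinguishes the two phenols of ring B. Methylating after the coupling saves protecting O4'. The demands are an aldehyde oxidation that spares electron-rich rings and a methylation that spares the aryl ester.

**8 back to 6 and 1.** The ester bond between the ring A carbonyl and O4' is cut. 1 supplies ring B with all its carbons in place, O4' free and O2' chelated. The forward step must activate the doubly ortho-substituted acid 6 (as 7) and discriminate between the two phenols of 1.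

**6 back to 5, 4, 2 and 1.** In turn, the C1 carboxyl is traced to a formyl group, the O2 and O5 benzyl bonds are cut, the C5–O bond is cut, and the O4 benzyl bond is cut. Ring A is ring B's starting compound plus one oxygen at C5, and C5 is para to the only free phenol of 2, which is where a persulfate hydroxylation strikes. One purchased aldehyde thus serves two rings, and the carboxyl carbon is never placed by an ambiguous substitution. The hydroxylation must succeed at a flanked para position, and the hydroquinone 4 must be handled without air.

## Other disconnections considered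

**Alternative 1:** The cut removes ring A altogether, at C1–C2 and C5–C6. C1, C6, the methyl group and the carbonyl remain as the but-2-ynoate ester A1 of the ring B–ring C phenol, and C2–C5 with three oxygens come from the silyloxyfuran A2. In the forward step A2 undergoes a Diels–Alder addition across the triple bond of A1. The oxygen bridge then opens by heterolysis of its bond to the silyloxy-bearing C2, and silyl loss and enolisation give A3, in which the former furan oxygen is the C5 hydroxyl.
- In favour: the whole hydroxyhydroquinone pattern arises in one step without an oxidation. The polarisation is matched, since the nucleophilic C5 of A2 should join the β-carbon of the ynoate. The hindered ring A ester bond is made beforehand as an unhindered acylation by an alkynoic acid, which is better than activating the doubly ortho-substituted acid 6 in step 5.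
- Against: a methyl-substituted ynoate is a sluggish dienophile that needs heat, while A2 is sensitive to heat and acid. An aryl ynoate is a Michael acceptor and an active ester, so open-chain conjugate addition without ring closure is a real competitor. A3 is a hydroquinone with two free phenols beside two aryl esters. The cycloaddition is the last carbon–carbon bond formation and is run on the most valuable intermediate.
- Comparison: both plans build one ring de novo and end with the same hydrogenolysis, so they are equal on the end game. The alternative builds the harder ring and avoids the persulfate step, and is the better plan on that point. The chosen annulation runs on cheap materials far from any depside bond, and is the safer plan on that point. Step economy is about equal, because A1 needs a ring B–ring C phenol with differentiated oxygens and A2 needs its own preparation.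

**Alternative 2:** The cut is at the acyl carbon–O4'' bond and at C1'–C6', so ring B is traced to an acyclic polyketone masked as the dioxinone A4, and ring C is the preformed phenol A5. In the forward step, heating A4 releases the acylketene A6, which A5 captures to give the aryl triketo-ester A7. Intramolecular aldol condensation of C2 onto the terminal ketone, dehydration and enolisation then give the resorcylate A8.
- In favour: the hindered ring B–ring C ester forms under neutral conditions without activating a hindered acid, which is better than step 10. Aromatisation is a spontaneous dehydration and needs no oxidant, which is better than step 11.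
- Against: A8 has O2' and O4' both free, whereas the target needs O2' methylated and O4' acylated. O4' can be acylated first, but the chelated O2' must then be methylated on a tridepside. In A7 the aryloxy group is a good leaving group, so closure of an enol oxygen onto the ester (pyranone formation with loss of A5) competes with the aldol path. A5 needs protecting-group steps to leave only O4'' free, and ring A still requires the acid 6.
- Comparison: the chosen plan spends its ring-forming step on ring C, where it removes a protecting group from O2''. The alternative spends it on ring B, which is the ring most cheaply bought (as 1). Mechanistically both are enolate condensations followed by aromatisation. The alternative is longer overall, because A4 and A5 each take several steps and an acylation and a methylation follow.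

**Alternative 3:** The cut is at the C1–carbonyl and carbonyl–O4' bonds, and the carbonyl carbon comes from carbon monoxide A10. In the forward step the aryl iodide A9 undergoes oxidative addition to zerovalent palladium (formed from Pd(OAc)2 and a wide-bite-angle bisphosphine), A10 inserts, and the phenol A11 with an amine base captures the acyl group to give A12.
- In favour: ring A needs neither a formyl group nor an acid, only a regioselective iodination. Ring C arrives aromatic, so no late dehydrogenation is needed, which is better than the chosen plan. A12 differs from 22 only by a benzyl ether on O2'', so the end game is equal.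
- Against: A9 is electron-rich and flanked by a benzyloxy and a methyl group, and A11 is an electron-poor, weakly nucleophilic phenol, so the acyl transfer is the hard step. At the temperatures such carbonylations need, the phenoxide of A11 and the amine base can transesterify the ring B–ring C ester that is already present. Hydrodeiodination and direct aryl ether formation compete.
- Comparison: step counts are similar, because A11 needs the same oxygen differentiation plus one more benzyl group. The alternative forms the most hindered ester catalytically where the chosen plan relies on acylium-type activation. The alternative is the more elegant on paper, and the chosen plan follows the longer-established reactivity for doubly ortho-substituted benzoates.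

Key step: step 9

**Remarks and assumptions (chemistry).**
- 1 is taken as a purchased compound. It is also one formylation step from orcinol.
- Ring A is unprimed, ring B primed and ring C doubly primed.
- 15, 16 and 18–20 are racemic mixtures of diastereomers and tautomers. They are drawn in the keto form without configuration because C1'' and C6'' become sp2 in step 11.
- O2'' and O4'' of 16 belong to one delocalised enolate and so share one acidity. The preference for O4'' in step 10 is therefore expected on steric grounds.
- The atom mapping of 16 onto ring C (ester on C1'', methyl on C6'', oxygens on C2'' and C4'') needed no correction.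

## Route

Step 1
Reactants: 1 2,4-dihydroxy-6-methylbenzaldehyde
Product: 2 4-(benzyloxy)-2-hydroxy-6-methylbenzaldehyde
Conditions: BnBr (1.05 equiv), NaHCO3, KI (cat.), MeCN, 80 °C
Reagents that add atoms: benzyl bromide, BrCc1ccccc1
Why: Williamson ether synthesis; the 2-OH is held in a hydrogen bond to the formyl group and is not deprotonated by hydrogencarbonate, so only the more acidic para-OH should be alkylated.

Step 2
Reactants: 2 4-(benzyloxy)-2-hydroxy-6-methylbenzaldehyde
Product: 4 4-(benzyloxy)-2,5-dihydroxy-6-methylbenzaldehyde, via aryl sulfate 3 (not isolated)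
Conditions: K2S2O8 (1.1 equiv), 2 M NaOH, pyridine (cosolvent), 0 °C to rt, argon; then 2 M HCl, 80 °C
Reagents that add atoms: potassium peroxodisulfate, [K+].[K+].[O-]S(=O)(=O)OOS(=O)(=O)[O-]
Why: Elbs persulfate oxidation; the phenoxide attacks peroxodisulfate through C5, its only free para position, and the aryl sulfate 3 is then hydrolysed by warm dilute acid. The reaction type is established for 2-hydroxybenzaldehydes, and the benzyl ether and the formyl group should tolerate cold alkaline persulfate and brief acid treatment.

Step 3
Reactants: 4 4-(benzyloxy)-2,5-dihydroxy-6-methylbenzaldehyde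
Product: 5 2,4,5-tris(benzyloxy)-6-methylbenzaldehyde
Conditions: BnBr (2.5 equiv), K2CO3, DMF, 60 °C, argon
Reagents that add atoms: benzyl bromide, BrCc1ccccc1
Why: Williamson benzylation of both remaining phenols; the chelated 2-OH and the flanked 5-OH need carbonate in warm DMF, and exclusion of air keeps the hydroquinone from oxidising before it is capped.

Step 4
Reactants: 5 2,4,5-tris(benzyloxy)-6-methylbenzaldehyde
Product: 6 2,4,5-tris(benzyloxy)-6-methylbenzoic acid
Conditions: NaClO2, NaH2PO4, 2-methylbut-2-ene, t-BuOH/THF/H2O, rt
Reagents that add atoms: sodium chlorite, [Na+].[O-]Cl=O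
Why: Pinnick oxidation of a hindered, non-enolisable aldehyde under buffered conditions; the alkene scavenger removes HOCl before it can chlorinate the electron-rich ring at C3.

Step 5
Reactants: 6 2,4,5-tris(benzyloxy)-6-methylbenzoic acid; 1 2,4-dihydroxy-6-methylbenzaldehyde
Product: 8 4-formyl-3-hydroxy-5-methylphenyl 2,4,5-tris(benzyloxy)-6-methylbenzoate, via mixed anhydride 7 (not isolated)
Conditions: (CF3CO)2O, toluene, rt; aq. NaHCO3 work-up
Reagents that add atoms: none
Why: Depside esterification through the mixed trifluoroacetic anhydride, which ionises readily to an alkoxy-stabilised acylium ion and so overcomes the double ortho substitution. Of the two phenols of 1 only O4 is free, the O2 hydroxyl being chelated to the formyl group, as in the classical coupling of such acids with orsellinate-type phenols.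

Step 6
Reactants: 8 4-formyl-3-hydroxy-5-methylphenyl 2,4,5-tris(benzyloxy)-6-methylbenzoate
Product: 9 4-formyl-3-methoxy-5-methylphenyl 2,4,5-tris(benzyloxy)-6-methylbenzoate
Conditions: MeI (5 equiv), K2CO3, dry DMF, rt
Reagents that add atoms: iodomethane, CI
Why: Williamson methylation of the chelated salicylaldehyde-type phenol; the aryl ester is shielded by two ortho substituents on its acyl side and the formyl-stabilised phenoxide is a poor acyl acceptor, so the depside bond should survive anhydrous carbonate at room temperature.

Step 7
Reactants: 9 4-formyl-3-methoxy-5-methylphenyl 2,4,5-tris(benzyloxy)-6-methylbenzoate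
Product: 10 2-methoxy-6-methyl-4-{[2,4,5-tris(benzyloxy)-6-methylbenzoyl]oxy}benzoic acid
Conditions: NaClO2, NaH2PO4, 2-methylbut-2-ene, t-BuOH/THF/H2O, rt
Reagents that add atoms: sodium chlorite, [Na+].[O-]Cl=O
Why: Pinnick oxidation at about pH 4, which leaves the aryl ester, the benzyl ethers and the methyl ether untouched and reveals the ring B carboxyl without any deprotection step.

Step 8
Reactants: 11 (E)-but-2-enoic acid (crotonic acid); 12 benzyl alcohol
Product: 13 benzyl (E)-but-2-enoate
Conditions: TsOH·H2O (cat.), toluene, reflux, Dean–Stark
Reagents that add atoms: none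
Why: Fischer esterification driven by azeotropic removal of water; the conjugated E-alkene is the thermodynamically preferred isomer and is retained.

Step 9
Reactants: 14 benzyl 3-oxobutanoate (benzyl acetoacetate); 13 benzyl (E)-but-2-enoate
Product: 16 benzyl 6-methyl-2,4-dioxocyclohexane-1-carboxylate, via Michael adduct 15 (not isolated)
Conditions: NaOCH2Ph (1.1 equiv, 1 M in PhCH2OH), toluene, 0 °C to 80 °C; then cold 1 M HCl
Reagents that add atoms: none
Why: Benzyloxide deprotonates 14 at the carbon between its two carbonyl groups, and this stabilised enolate adds to the β-carbon of 13 (Michael addition), forming C1''–C6'' and giving the diester 15. Proton exchange in the alkoxide medium then produces the enolate of the acetyl methyl group, whose carbon attacks the crotonate-derived ester carbonyl in a Dieckmann (intramolecular Claisen) condensation, a 6-exo-trig closure that forms C3''–C4'' and expels benzyloxide. Both steps are reversible and are pulled forward by deprotonation of the resulting cyclic 1,3-dione, a vinylogous acid far more acidic than benzyl alcohol, which is why a full equivalent of base is used and the product is released only on acidification. The closest known reaction is the alkoxide-mediated condensation of alkyl acetoacetates with alkyl crotonates to alkyl dihydroorsellinates. Regiocontrol is built into the substrates: only the doubly activated carbon of 14 is a competent Michael donor, and only its acetyl methyl group can reach the remote ester through a six-membered transition state, so the methyl group ends on the carbon next to the ester-bearing one. Using the benzyl ester in both partners together with benzyloxide makes every transesterification degenerate. The two new sp3 centres C1'' and C6'' form as a racemic, base-equilibrated mixture (trans expected to dominate), which needs no control because both are destroyed in step 11.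

Step 10
Reactants: 10 2-methoxy-6-methyl-4-{[2,4,5-tris(benzyloxy)-6-methylbenzoyl]oxy}benzoic acid; 16 benzyl 6-methyl-2,4-dioxocyclohexane-1-carboxylate
Product: 18 benzyl 4-[(2-methoxy-6-methyl-4-{[2,4,5-tris(benzyloxy)-6-methylbenzoyl]oxy}benzoyl)oxy]-6-methyl-2-oxocyclohex-3-ene-1-carboxylate, via acid chloride 17 (not isolated)
Conditions: (COCl)2, DMF (cat.), CH2Cl2, 0 °C to rt, evaporate; then 16, Et3N, CH2Cl2, 0 °C to rt
Reagents that add atoms: none
Why: Acid chloride formation under DMF catalysis followed by O-acylation of the triethylammonium enolate of the vinylogous acid (enol ester formation of a cyclic 1,3-dione). O4'' lies between two CH groups whereas O2'' is next to the ester-bearing C1'', so the bulky 2,6-disubstituted aroyl chloride should go to O4'', and leaving out nucleophilic catalysts avoids O-to-C acyl migration to C3''.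

Step 11
Reactants: 18 benzyl 4-[(2-methoxy-6-methyl-4-{[2,4,5-tris(benzyloxy)-6-methylbenzoyl]oxy}benzoyl)oxy]-6-methyl-2-oxocyclohex-3-ene-1-carboxylate
Product: 22 benzyl 2-hydroxy-4-[(2-methoxy-6-methyl-4-{[2,4,5-tris(benzyloxy)-6-methylbenzoyl]oxy}benzoyl)oxy]-6-methylbenzoate, via selenide 19 (not isolated), via selenoxide 20 (not isolated), via dienone 21 (not isolated)
Conditions: PhSeCl (1.05 equiv), pyridine, CH2Cl2, 0 °C; then 30% H2O2, CH2Cl2, 0 °C to rt
Reagents that add atoms: none
Why: Selenenylation of the β-keto ester at C1'' from the face opposite the C6'' methyl group (as for 2-oxocycloalkanecarboxylates), oxidation to the selenoxide and syn-elimination toward C6''–H, the only β-hydrogen, give the cross-conjugated dienone 21. This tautomerises by moving a C5'' hydrogen to O2'' and so aromatises ring C; the stereocentres of 19 and 20 are transient.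

Step 12
Reactants: 22 benzyl 2-hydroxy-4-[(2-methoxy-6-methyl-4-{[2,4,5-tris(benzyloxy)-6-methylbenzoyl]oxy}benzoyl)oxy]-6-methylbenzoate
Product: 23 2-hydroxy-4-[(2-methoxy-6-methyl-4-{[2,4,5-trihydroxy-6-methylbenzoyl]oxy}benzoyl)oxy]-6-methylbenzoic acid
Conditions: H2 (1 atm), 10% Pd/C, EtOAc/THF, rt; filtration and evaporation under argon
Reagents that add atoms: none
Why: Hydrogenolysis of the three aryl benzyl ethers and the benzyl ester over palladium metal; aryl esters, the methyl ether and the arenes are inert under these neutral conditions, which is the established end game for depsides.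

## Compound list

1 | 2,4-dihydroxy-6-methylbenzaldehyde | Cc1cc(O)cc(O)c1C=O | starting material
2 | 4-(benzyloxy)-2-hydroxy-6-methylbenzaldehyde | Cc1cc(OCc2ccccc2)cc(O)c1C=O | intermediate
3 | potassium 6-(benzyloxy)-3-formyl-4-hydroxy-2-methylphenyl sulfate | Cc1c(C=O)c(O)cc(OCc2ccccc2)c1OS(=O)(=O)[O-].[K+] | intermediate (not isolated)
4 | 4-(benzyloxy)-2,5-dihydroxy-6-methylbenzaldehyde | Cc1c(O)c(OCc2ccccc2)cc(O)c1C=O | intermediate
5 | 2,4,5-tris(benzyloxy)-6-methylbenzaldehyde | Cc1c(OCc2ccccc2)c(OCc2ccccc2)cc(OCc2ccccc2)c1C=O | intermediate
6 | 2,4,5-tris(benzyloxy)-6-methylbenzoic acid | Cc1c(OCc2ccccc2)c(OCc2ccccc2)cc(OCc2ccccc2)c1C(=O)O | intermediate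
7 | 2,4,5-tris(benzyloxy)-6-methylbenzoic trifluoroacetic anhydride | Cc1c(OCc2ccccc2)c(OCc2ccccc2)cc(OCc2ccccc2)c1C(=O)OC(=O)C(F)(F)F | intermediate (not isolated)
8 | 4-formyl-3-hydroxy-5-methylphenyl 2,4,5-tris(benzyloxy)-6-methylbenzoate | Cc1cc(OC(=O)c2c(OCc3ccccc3)cc(OCc3ccccc3)c(OCc3ccccc3)c2C)cc(O)c1C=O | intermediate
9 | 4-formyl-3-methoxy-5-methylphenyl 2,4,5-tris(benzyloxy)-6-methylbenzoate | COc1cc(OC(=O)c2c(OCc3ccccc3)cc(OCc3ccccc3)c(OCc3ccccc3)c2C)cc(C)c1C=O | intermediate
10 | 2-methoxy-6-methyl-4-{[2,4,5-tris(benzyloxy)-6-methylbenzoyl]oxy}benzoic acid | COc1cc(OC(=O)c2c(OCc3ccccc3)cc(OCc3ccccc3)c(OCc3ccccc3)c2C)cc(C)c1C(=O)O | intermediate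
11 | (E)-but-2-enoic acid (crotonic acid) | C/C=C/C(=O)O | starting material
12 | benzyl alcohol | OCc1ccccc1 | starting material
13 | benzyl (E)-but-2-enoate | C/C=C/C(=O)OCc1ccccc1 | intermediate
14 | benzyl 3-oxobutanoate (benzyl acetoacetate) | CC(=O)CC(=O)OCc1ccccc1 | starting material
15 | dibenzyl 2-acetyl-3-methylpentanedioate (racemic diastereomer mixture) | CC(=O)C(C(=O)OCc1ccccc1)C(C)CC(=O)OCc1ccccc1 | intermediate (not isolated)
16 | benzyl 6-methyl-2,4-dioxocyclohexane-1-carboxylate (racemic; keto form drawn) | CC1CC(=O)CC(=O)C1C(=O)OCc1ccccc1 | intermediate
17 | 2-methoxy-6-methyl-4-{[2,4,5-tris(benzyloxy)-6-methylbenzoyl]oxy}benzoyl chloride | COc1cc(OC(=O)c2c(OCc3ccccc3)cc(OCc3ccccc3)c(OCc3ccccc3)c2C)cc(C)c1C(=O)Cl | intermediate (not isolated)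
18 | benzyl 4-[(2-methoxy-6-methyl-4-{[2,4,5-tris(benzyloxy)-6-methylbenzoyl]oxy}benzoyl)oxy]-6-methyl-2-oxocyclohex-3-ene-1-carboxylate (racemic diastereomer mixture) | COc1cc(OC(=O)c2c(OCc3ccccc3)cc(OCc3ccccc3)c(OCc3ccccc3)c2C)cc(C)c1C(=O)OC1=CC(=O)C(C(=O)OCc2ccccc2)C(C)C1 | intermediate
19 | benzyl 4-[(2-methoxy-6-methyl-4-{[2,4,5-tris(benzyloxy)-6-methylbenzoyl]oxy}benzoyl)oxy]-6-methyl-2-oxo-1-(phenylselanyl)cyclohex-3-ene-1-carboxylate (racemic) | COc1cc(OC(=O)c2c(OCc3ccccc3)cc(OCc3ccccc3)c(OCc3ccccc3)c2C)cc(C)c1C(=O)OC1=CC(=O)C([Se]c2ccccc2)(C(=O)OCc2ccccc2)C(C)C1 | intermediate (not isolated)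
20 | benzyl 4-[(2-methoxy-6-methyl-4-{[2,4,5-tris(benzyloxy)-6-methylbenzoyl]oxy}benzoyl)oxy]-6-methyl-2-oxo-1-(phenylseleninyl)cyclohex-3-ene-1-carboxylate (racemic) | COc1cc(OC(=O)c2c(OCc3ccccc3)cc(OCc3ccccc3)c(OCc3ccccc3)c2C)cc(C)c1C(=O)OC1=CC(=O)C([Se](=O)c2ccccc2)(C(=O)OCc2ccccc2)C(C)C1 | intermediate (not isolated)
21 | benzyl 4-[(2-methoxy-6-methyl-4-{[2,4,5-tris(benzyloxy)-6-methylbenzoyl]oxy}benzoyl)oxy]-2-methyl-6-oxocyclohexa-1,4-diene-1-carboxylate | COc1cc(OC(=O)c2c(OCc3ccccc3)cc(OCc3ccccc3)c(OCc3ccccc3)c2C)cc(C)c1C(=O)OC1=CC(=O)C(C(=O)OCc2ccccc2)=C(C)C1 | intermediate (not isolated)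
22 | benzyl 2-hydroxy-4-[(2-methoxy-6-methyl-4-{[2,4,5-tris(benzyloxy)-6-methylbenzoyl]oxy}benzoyl)oxy]-6-methylbenzoate | COc1cc(OC(=O)c2c(OCc3ccccc3)cc(OCc3ccccc3)c(OCc3ccccc3)c2C)cc(C)c1C(=O)Oc1cc(C)c(C(=O)OCc2ccccc2)c(O)c1 | intermediate
23 | 2-hydroxy-4-[(2-methoxy-6-methyl-4-{[2,4,5-trihydroxy-6-methylbenzoyl]oxy}benzoyl)oxy]-6-methylbenzoic acid | COc1cc(OC(=O)c2c(O)cc(O)c(O)c2C)cc(C)c1C(=O)Oc1cc(C)c(C(=O)O)c(O)c1 | target

## Step count and least certain steps

Total: 12 steps. Longest linear sequence: 10 steps (steps 1–7, then 10–12). The ring C branch (steps 8 and 9) joins at step 10.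

**Step 9 (key step).** The Michael addition is reversible, and benzyloxide can add to 13 in conjugate fashion or promote self-condensation of 14. Traces of hydroxide would saponify the β-keto ester, which then decarboxylates. Any of these would lower the conversion to 16. The fallback inverts the order of the two bond formations; it sets out from 11 and 14 and returns at 16. 11 would be converted (EDC·HCl, MeNHOMe·HCl, N-methylmorpholine, CH2Cl2) into (E)-N-methoxy-N-methylbut-2-enamide F1. The dianion of 14 (LiN(iPr)2, 2.2 equiv, THF, −78 °C) would be acylated at its terminal carbon by F1 to give benzyl (E)-3,5-dioxooct-6-enoate F2, forming C3''–C4'' first. F2 would then close C1''–C6'' by intramolecular Michael addition (6-endo-trig; NaOCH2Ph, 1 equiv, THF, then acid) to 16, the stable dione enolate being the thermodynamic sink.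

**Step 2.** Attack of the phenoxide on peroxodisulfate at the flanked C5 may be slow. One-electron oxidation to polymeric material and air oxidation of the hydroquinone in the alkaline medium may consume the substrate. The fallback brings in the C5 oxygen by aryl migration instead; it sets out from 1 and returns at 5. Exhaustive benzylation of 1 (BnBr, K2CO3, DMF) would give 2,4-bis(benzyloxy)-6-methylbenzaldehyde F3. Baeyer–Villiger oxidation (mCPBA, CH2Cl2) would give 2,4-bis(benzyloxy)-6-methylphenyl formate F4, and methanolysis (K2CO3, MeOH) 2,4-bis(benzyloxy)-6-methylphenol F5. Benzylation would give 1,2,5-tris(benzyloxy)-3-methylbenzene F6. Vilsmeier–Haack formylation (POCl3, DMF) at the position para to one benzyloxy group and between the methyl and another benzyloxy group would give 5. The regiochemistry of that formylation is the weak point of this detour.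

**Step 10.** Acyl transfer may go to the wrong site of the ambident enolate (O2'' or C3''), or the hindered acid chloride may react too slowly and the enol ester may scramble. The fallback gives up the dihydro ring at this stage; it sets out from 10 and returns at 22, replacing steps 10 and 11. Purchased orsellinic acid would be alkylated on the carboxylate only (BnBr, KHCO3, DMF) to benzyl 2,4-dihydroxy-6-methylbenzoate F7. 10 with (CF3CO)2O in toluene would form 2-methoxy-6-methyl-4-{[2,4,5-tris(benzyloxy)-6-methylbenzoyl]oxy}benzoic trifluoroacetic anhydride F8, which would acylate the free, non-chelated 4-OH of F7 to give 22.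

**Step 11.** Electrophilic selenenylation may compete at C3 of the electron-rich ring A. Poor facial selectivity at C1'' would leave a selenoxide with no syn β-hydrogen. Peroxide or selenium-derived oxidants may attack the enol ester. The fallback replaces the syn-elimination by halogenation and base-induced elimination; it sets out from 18 and returns at 22. Bromination at C1'' (N-bromosuccinimide, CH2Cl2, 0 °C) would give benzyl 1-bromo-4-[(2-methoxy-6-methyl-4-{[2,4,5-tris(benzyloxy)-6-methylbenzoyl]oxy}benzoyl)oxy]-6-methyl-2-oxocyclohex-3-ene-1-carboxylate F9. Dehydrobromination with Et3N in CH2Cl2 across C1''–C6'' would then give 22 after tautomerisation.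

**Step 6.** Carbonate or the phenoxide of 8 may cleave or transfer the aryl ester during the slow alkylation of the chelated phenol. The fallback installs the methyl ether before the depside bond exists; it sets out from 2 and 6 and returns at 9. Methylation of 2 (MeI, K2CO3, DMF) would give 4-(benzyloxy)-2-methoxy-6-methylbenzaldehyde F10. Brief hydrogenolysis (H2, 10% Pd/C, EtOAc) would give 4-hydroxy-2-methoxy-6-methylbenzaldehyde F11, which would be coupled with 6 through 7 ((CF3CO)2O, toluene) to give 9.

## Further compounds

F1 | step 9 | (E)-N-methoxy-N-methylbut-2-enamide | C/C=C/C(=O)N(C)OC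
F2 | step 9 | benzyl (E)-3,5-dioxooct-6-enoate | C/C=C/C(=O)CC(=O)CC(=O)OCc1ccccc1
F3 | step 2 | 2,4-bis(benzyloxy)-6-methylbenzaldehyde | Cc1cc(OCc2ccccc2)cc(OCc2ccccc2)c1C=O
F4 | step 2 | 2,4-bis(benzyloxy)-6-methylphenyl formate | Cc1cc(OCc2ccccc2)cc(OCc2ccccc2)c1OC=O
F5 | step 2 | 2,4-bis(benzyloxy)-6-methylphenol | Cc1cc(OCc2ccccc2)cc(OCc2ccccc2)c1O
F6 | step 2 | 1,2,5-tris(benzyloxy)-3-methylbenzene | Cc1cc(OCc2ccccc2)cc(OCc2ccccc2)c1OCc1ccccc1
F7 | step 10 | benzyl 2,4-dihydroxy-6-methylbenzoate | Cc1cc(O)cc(O)c1C(=O)OCc1ccccc1
F8 | step 10 | 2-methoxy-6-methyl-4-{[2,4,5-tris(benzyloxy)-6-methylbenzoyl]oxy}benzoic trifluoroacetic anhydride | COc1cc(OC(=O)c2c(OCc3ccccc3)cc(OCc3ccccc3)c(OCc3ccccc3)c2C)cc(C)c1C(=O)OC(=O)C(F)(F)F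
F9 | step 11 | benzyl 1-bromo-4-[(2-methoxy-6-methyl-4-{[2,4,5-tris(benzyloxy)-6-methylbenzoyl]oxy}benzoyl)oxy]-6-methyl-2-oxocyclohex-3-ene-1-carboxylate | COc1cc(OC(=O)c2c(OCc3ccccc3)cc(OCc3ccccc3)c(OCc3ccccc3)c2C)cc(C)c1C(=O)OC1=CC(=O)C(Br)(C(=O)OCc2ccccc2)C(C)C1
F10 | step 6 | 4-(benzyloxy)-2-methoxy-6-methylbenzaldehyde | COc1cc(OCc2ccccc2)cc(C)c1C=O
F11 | step 6 | 4-hydroxy-2-methoxy-6-methylbenzaldehyde | COc1cc(O)cc(C)c1C=O
A1 | alternative 1 | 4-({3-(benzyloxy)-4-[(benzyloxy)carbonyl]-5-methylphenoxy}carbonyl)-3-methoxy-5-methylphenyl but-2-ynoate | CC#CC(=O)Oc1cc(C)c(C(=O)Oc2cc(C)c(C(=O)OCc3ccccc3)c(OCc3ccccc3)c2)c(OC)c1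
A2 | alternative 1 | 4-(benzyloxy)-2-[(tert-butyldimethylsilyl)oxy]furan | CC(C)(C)[Si](C)(C)Oc1cc(OCc2ccccc2)co1
A3 | alternative 1 | benzyl 2-(benzyloxy)-4-[(4-{[4-(benzyloxy)-2,5-dihydroxy-6-methylbenzoyl]oxy}-2-methoxy-6-methylbenzoyl)oxy]-6-methylbenzoate | Cc1c(O)c(OCc2ccccc2)cc(O)c1C(=O)Oc1cc(C)c(C(=O)Oc2cc(C)c(C(=O)OCc3ccccc3)c(OCc3ccccc3)c2)c(OC)c1
A4 | alternative 2 | 6-(2,4-dioxopentyl)-2,2-dimethyl-4H-1,3-dioxin-4-one | CC(=O)CC(=O)CC1=CC(=O)OC(C)(C)O1
A5 | alternative 2 | benzyl 2-(benzyloxy)-4-hydroxy-6-methylbenzoate | Cc1cc(O)cc(OCc2ccccc2)c1C(=O)OCc1ccccc1
A6 | alternative 2 | 3,5-dioxohexanoylketene (1-oxohept-1-ene-3,5,7-trione chain) | CC(=O)CC(=O)CC(=O)C=C=O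
A7 | alternative 2 | 3-(benzyloxy)-4-[(benzyloxy)carbonyl]-5-methylphenyl 3,5,7-trioxooctanoate | CC(=O)CC(=O)CC(=O)CC(=O)Oc1cc(C)c(C(=O)OCc2ccccc2)c(OCc2ccccc2)c1
A8 | alternative 2 | benzyl 2-(benzyloxy)-4-[(2,4-dihydroxy-6-methylbenzoyl)oxy]-6-methylbenzoate | Cc1cc(O)cc(O)c1C(=O)Oc1cc(C)c(C(=O)OCc2ccccc2)c(OCc2ccccc2)c1
A9 | alternative 3 | 1,2,5-tris(benzyloxy)-4-iodo-3-methylbenzene | Cc1c(I)c(OCc2ccccc2)cc(OCc2ccccc2)c1OCc1ccccc1
A10 | alternative 3 | carbon monoxide | [C-]#[O+]
A11 | alternative 3 | benzyl 2-(benzyloxy)-4-[(4-hydroxy-2-methoxy-6-methylbenzoyl)oxy]-6-methylbenzoate | COc1cc(O)cc(C)c1C(=O)Oc1cc(C)c(C(=O)OCc2ccccc2)c(OCc2ccccc2)c1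
A12 | alternative 3 | benzyl 2-(benzyloxy)-4-[(2-methoxy-6-methyl-4-{[2,4,5-tris(benzyloxy)-6-methylbenzoyl]oxy}benzoyl)oxy]-6-methylbenzoate | COc1cc(OC(=O)c2c(OCc3ccccc3)cc(OCc3ccccc3)c(OCc3ccccc3)c2C)cc(C)c1C(=O)Oc1cc(C)c(C(=O)OCc2ccccc2)c(OCc2ccccc2)c1
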